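**Plan**

Numbering: ten-membered ring C1–C10; cyclohexene C1, C10–C14; lactone C7–O–C19–C17–C8; C15 on C1, C16 on C5, C18 on C17, C20 on C11.
Cuts, in retrosynthetic order: the four acetates; C8–C17 (lactone, from a C7 2-bromopropanoate and a C8 ketone); C4–C5 (ten-membered ring); C6–C7, C8–C9 and C2–C3 (side arms); last C1–C14 and C10–C11 (cyclohexene).
Enabling feature: in the cyclohexene the quaternary C1 lies between oxygenated C14 and methine C10, C2 and C9 are trans and O14 is cis to C2. This is the pattern an endo [4+2] of an (E)-2-methyl enal (C2, C1, C10, C9) with a 1-alkoxy-3-silyloxy diene (C14 to C11) delivers.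
Forward order: cyclohexene (step 5), C2 arm, C11=C12 olefin, C9 arm, ten-membered ring (step 21), γ-lactone (step 25), acetates.
Stereochemistry: C1, C10, C14 from the catalyst-controlled endo cycloaddition; C2 by chelation to the C14 ether; C9 by an oxazolidinone aldol; C7 by asymmetric transfer hydrogenation; C8 and C17 from C7 in the lactone closure; C5=C6 geometry from trans-hydroalumination.

Key step: step 5

Remark (assumption): the facial sense of the oxazaborolidinium catalyst is taken from the accepted model for 2-substituted enals (boron anti to the alkene, formyl C–H···O contact, s-trans enal); on that basis the (R)-catalyst is assigned.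

**Route**

Step 1
Reactants: 1 pent-1-yn-3-ol
Product: 2 pent-1-yn-3-one
Conditions: CrO3, H2SO4 (Jones reagent), acetone, 0 °C
Reagents that add atoms: none
Why: Jones oxidation of a secondary propargylic alcohol stops cleanly at the ynone, and no stereocentre is involved.

Step 2
Reactants: 2 pent-1-yn-3-one; 3 4-methoxybenzyl alcohol
Product: 4 (E)-1-(4-methoxybenzyloxy)pent-1-en-3-one
Conditions: DABCO (10 mol%), CH2Cl2, 0 °C → rt
Reagents that add atoms: none
Why: amine-catalysed oxa-Michael addition of an alcohol to an ynone should give the (E)-β-alkoxy enone as the thermodynamically preferred isomer.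

Step 3
Reactants: 4 (E)-1-(4-methoxybenzyloxy)pent-1-en-3-one
Product: 5 (1E,3Z)-1-(4-methoxybenzyloxy)-3-(tert-butyldimethylsilyloxy)penta-1,3-diene
Conditions: TBSOTf, Et3N, Et2O, 0 °C
Reagents that add atoms: tert-butyldimethylsilyl trifluoromethanesulfonate, CC(C)(C)[Si](C)(C)OS(=O)(=O)C(F)(F)F
Why: soft enolisation (silyl triflate/amine) of the ethyl ketone should give the (Z)-silyl enol ether, in which the methyl group avoids the vinyl group, and so a diene with both terminal substituents outside.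

Step 4
Reactants: 6 (tert-butyldimethylsilyloxy)acetaldehyde; 7 2-(triphenylphosphoranylidene)propanal
Product: 8 (E)-4-(tert-butyldimethylsilyloxy)-2-methylbut-2-enal
Conditions: toluene, 80 °C
Reagents that add atoms: none
Why: Wittig olefination with a stabilised formyl ylide is (E)-selective and reacts only with the more electrophilic saturated aldehyde.

Step 5
Reactants: 5 diene; 8 enal
Product: 9 cycloadduct (1R,2S,5S,6S)-4-(tert-butyldimethylsilyloxy)-6-[(tert-butyldimethylsilyloxy)methyl]-2-(4-methoxybenzyloxy)-1,5-dimethylcyclohex-3-ene-1-carbaldehyde (ring C1/C2/C5/C6 = C1/C14/C11/C10; CHO cis to OPMB and to the C11 methyl; trans to the C9 arm)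
Conditions: (R)-o-tolyl-CBS oxazaborolidine (20 mol%), Tf2NH (18 mol%), CH2Cl2, −78 °C
Reagents that add atoms: none
Why: The protonated oxazaborolidine binds the formyl oxygen of 8 anti to the alkene and lowers the LUMO of the C=C bond, which undergoes a concerted, asynchronous [4+2] addition in which the nucleophilic diene terminus C11 bonds to the β-carbon C10 and the alkoxy-bearing terminus C14 to the α-carbon C1; the closest known reaction type is the oxazaborolidinium-catalysed Diels–Alder reaction of 2-substituted enals with silyloxy dienes. The six-membered ring closes in this single intermolecular cycloaddition, suprafacial on both partners. The trans relation of C2 and C9 follows from the (E)-enal, the cis relation of O14 to the formyl group from the endo orientation of the activated CHO, and the C11 methyl (cis to O14, removed later) from the (3Z)-enol ether. The absolute configuration is set by the catalyst, whose aryl group covers one face of the bound enal, so that with the (R)-catalyst the diene should add to the Si face of C1. Regio-, endo-, facial and peri-selectivity (C=C over C=O) are needed: the 1-alkoxy and 3-silyloxy donors polarise the diene toward C11, the formyl group directs endo, the catalyst selects the face, and the carbonyl-bound α-methyl enal presents its olefin, not its carbonyl, to the diene.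

Step 6
Reactants: 9 cycloadduct; 10 vinylmagnesium bromide
Product: 11 (2S)-allylic alcohol (formyl group of 9 converted into CH(OH)CH=CH2; C3=C4 vinyl)
Conditions: MgBr2·OEt2, CH2Cl2, −78 °C; then 10 (THF solution); aq. NH4Cl
Reagents that add atoms: none
Why: Cram-chelate-controlled Grignard addition: magnesium bridges the aldehyde and C14 ether oxygens in a six-membered chelate, and the vinyl group should add from the side of the C15 methyl, away from C10, to give the (2S) carbinol.

Step 7
Reactants: 11 allylic alcohol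
Product: 12 C2 tert-butyldimethylsilyl ether of 11
Conditions: TBSOTf, 2,6-lutidine, CH2Cl2, 0 °C
Reagents that add atoms: tert-butyldimethylsilyl trifluoromethanesulfonate, CC(C)(C)[Si](C)(C)OS(=O)(=O)C(F)(F)F
Why: silylation with a silyl triflate and a hindered base protects the neopentyl secondary alcohol and leaves the silyl enol ether untouched.

Step 8
Reactants: 12 silyl enol ether
Product: 13 C12 ketone (C2 and C9 silyl ethers and C14 PMB ether retained)
Conditions: TBAF, AcOH, THF, −78 °C
Reagents that add atoms: none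
Why: fluoride cleaves the enol silyl ether far faster than the alkyl silyl ethers, and immediate protonation at C13 by acetic acid at low temperature should suppress β-elimination of the C14 ether.

Step 9
Reactants: 13 ketone
Product: 14 C11=C12 enol triflate (tetrasubstituted; C20 on C11)
Conditions: Tf2O, 2,6-di-tert-butyl-4-methylpyridine, CH2Cl2, 0 °C → rt
Reagents that add atoms: trifluoromethanesulfonic anhydride, O=S(=O)(OS(=O)(=O)C(F)(F)F)C(F)(F)F
Why: electrophilic O-triflation with a hindered pyridine base gives the more substituted (thermodynamic) enol triflate without forming an enolate, so the C14 ether should not eliminate; the C11 stereocentre is removed here.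

Step 10
Reactants: 14 enol triflate
Product: 15 cyclohexene with the C11=C12 olefin (C12–H)
Conditions: Pd(OAc)2 (5 mol%), PPh3 (10 mol%), HCO2H, n-Bu3N, DMF, 60 °C
Reagents that add atoms: none
Why: palladium-catalysed formate reduction of an enol triflate (oxidative addition, decarboxylation of formate, reductive elimination) replaces OTf by H without moving the double bond.

Step 11
Reactants: 15 bis-silyl ether
Product: 16 C9 primary alcohol
Conditions: CSA (10 mol%), MeOH/CH2Cl2, 0 °C
Reagents that add atoms: none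
Why: acid-catalysed methanolysis removes the unhindered primary silyl ether selectively; the neopentyl secondary silyl ether at C2 and the PMB ether should remain.

Step 12
Reactants: 16 primary alcohol
Product: 17 C9 aldehyde (β,γ-unsaturated; used directly without chromatography)
Conditions: Dess–Martin periodinane, CH2Cl2, 0 °C → rt
Reagents that add atoms: none
Why: Dess–Martin oxidation is neutral, which should avoid epimerisation at C10 and migration of the C11=C12 bond into conjugation.

Step 13
Reactants: 18 3,4-dimethoxybenzyl alcohol; 19 bromoacetic acid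
Product: 20 2-(3,4-dimethoxybenzyloxy)acetic acid
Conditions: NaH, THF, 0 °C → reflux; then aq. HCl
Reagents that add atoms: none
Why: Williamson etherification of the sodium alkoxide with sodium bromoacetate is a standard route to alkoxyacetic acids.

Step 14
Reactants: 20 2-(3,4-dimethoxybenzyloxy)acetic acid; 21 (R)-4-benzyl-2-oxazolidinone
Product: 23 (R)-4-benzyl-3-[2-(3,4-dimethoxybenzyloxy)acetyl]oxazolidin-2-one, via mixed pivalic anhydride 22 (not isolated)
Conditions: PivCl, Et3N, THF, −20 °C; then 21, LiCl, rt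
Reagents that add atoms: none
Why: N-acylation of the oxazolidinone by a mixed pivalic anhydride under lithium chloride activation takes place at the less hindered acyl group.

Step 15
Reactants: 23 glycolyl oxazolidinone; 17 C9 aldehyde
Product: 25 syn-aldol adduct (8R,9S) carrying the C7 acyl oxazolidinone; C8 ODMB; C9 OH, via dibutylboron (Z)-enolate 24 (not isolated)
Conditions: Bu2BOTf, Et3N, CH2Cl2, −78 → 0 °C; then 17, −78 → 0 °C; pH 7 buffer, MeOH, H2O2
Reagents that add atoms: none
Why: Evans syn-aldol reaction: the (Z)-boron enolate reacts through a chair Zimmerman–Traxler transition state in which the (R)-auxiliary selects the aldehyde face and sets C9 as (S) (C8 is oxidised later); a (Z)-enolate also prefers the anti-Felkin face of the α-branched aldehyde, so auxiliary and substrate should reinforce each other.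

Step 16
Reactants: 25 aldol adduct
Product: 26 C7 Weinreb amide (N-methoxy-N-methyl amide; C9 OH free)
Conditions: MeNHOMe·HCl, AlMe3, CH2Cl2, −20 → 0 °C
Reagents that add atoms: N,O-dimethylhydroxylamine hydrochloride, CNOC.Cl
Why: aluminium amide transamination of a β-hydroxy acyl oxazolidinone is assisted by the aluminium alkoxide of the free hydroxyl and releases the auxiliary without epimerisation at C8.

Step 17
Reactants: 26 Weinreb amide
Product: 27 C9 triethylsilyl ether of 26
Conditions: TESOTf, 2,6-lutidine, CH2Cl2, −78 °C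
Reagents that add atoms: triethylsilyl trifluoromethanesulfonate, CC[Si](CC)(CC)OS(=O)(=O)C(F)(F)F
Why: silyl triflate silylation protects the hindered secondary alcohol under conditions that leave the benzylic ethers intact.

Step 18
Reactants: 27 Weinreb amide; 28 tert-butyldimethyl(prop-2-yn-1-yloxy)silane
Product: 30 ynone (C7 ketone; C5≡C6; C16 OTBS), via lithium acetylide 29 (not isolated)
Conditions: n-BuLi, THF, −78 °C; then 27, −78 → −20 °C; aq. NH4Cl
Reagents that add atoms: none
Why: acetylide addition to a Weinreb amide stops at the chelated tetrahedral intermediate and gives the ynone on work-up.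

Step 19
Reactants: 30 ynone
Product: 31 (7S)-propargylic alcohol
Conditions: Ru[(R,R)-TsDPEN](p-cymene) (2 mol%), i-PrOH, rt
Reagents that add atoms: none
Why: Noyori asymmetric transfer hydrogenation of ynones is catalyst-controlled and base-free; the (R,R)-catalyst should deliver hydride to the face that gives the (7S) alcohol (7,8-anti), with the alkyne as the π-recognition group.

Step 20
Reactants: 31 propargylic alcohol
Product: 33 (Z)-vinyl iodide (iodine on C5 cis to C7; C7 OH free), via cyclic alkenylalanate 32 (not isolated)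
Conditions: Red-Al, THF, 0 °C → rt; then I2, −78 → 0 °C; Rochelle salt
Reagents that add atoms: iodine, II
Why: hydroxyl-directed trans-hydroalumination delivers hydride to C6 and aluminium to C5 within a five-membered ring, and iodinolysis with retention fixes the C5=C6 geometry with iodine cis to C7.

Step 21
Reactants: 33 vinyl iodide
Product: 35 ten-membered carbocycle (new C4–C5 bond; C5=C6 with C4 and C7 cis; C7 OH free), via B-alkyl-9-BBN borane 34 (not isolated)
Conditions: 9-BBN, THF, rt; then Pd(dppf)Cl2 (20 mol%), AsPh3 (20 mol%), Cs2CO3, DMF/THF/H2O, 50 °C, slow addition (2 mM)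
Reagents that add atoms: none
Why: 9-BBN hydroborates only the terminal C3=C4 olefin at C4, and intramolecular B-alkyl Suzuki–Miyaura coupling with the alkenyl iodide proceeds with retention, a ring closure established for nine-membered carbocycles with trisubstituted olefins.

Step 22
Reactants: 35 macrocyclic alcohol; 36 2-bromopropanoyl bromide
Product: 37 C7 2-bromopropanoate (epimers at the bromine-bearing carbon)
Conditions: pyridine, CH2Cl2, 0 °C
Reagents that add atoms: none
Why: acylation of the only free hydroxyl with an acid bromide; the configuration at the bromine-bearing carbon is irrelevant because it becomes an enolate.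

Step 23
Reactants: 37 bromo ester
Product: 38 C8 alcohol
Conditions: DDQ (1.1 equiv), CH2Cl2/pH 7 buffer, 0 °C
Reagents that add atoms: none
Why: DDQ oxidises the electron-richer 3,4-dimethoxybenzyl ether faster than the hindered 4-methoxybenzyl ether at C14, so only the C8 hydroxyl should be freed.

Step 24
Reactants: 38 C8 alcohol
Product: 39 C8 ketone
Conditions: Dess–Martin periodinane, CH2Cl2, 0 °C → rt
Reagents that add atoms: none
Why: Dess–Martin oxidation of the secondary alcohol under neutral conditions should not epimerise the flanking oxygenated centres C7 and C9.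

Step 25
Reactants: 39 keto bromo ester
Product: 41 trans-fused γ-lactone (8S,17R) with tertiary C8 OH and C18 methyl, via samarium(III) enolate 40 (not isolated)
Conditions: SmI2 (2.2 equiv), THF, −78 °C; aq. NH4Cl
Reagents that add atoms: none
Why: samarium(II)-mediated intramolecular Reformatsky reaction: the enolate adds to the C8 ketone through a chelated transition state with the ester oxygen perpendicular to the carbonyl and the ring backbone antiperiplanar across C7–C8, so the (7S) centre should fix the face (C8 OH cis to C6, trans-fused lactone) and the C18 methyl should take the side away from C9 (cis to the hydroxyl).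

Step 26
Reactants: 41 lactone
Product: 42 C14 alcohol
Conditions: DDQ, CH2Cl2/pH 7 buffer, 0 °C → rt
Reagents that add atoms: none
Why: oxidative cleavage of the remaining PMB ether with DDQ; C2 is still silylated, so no benzylidene acetal can form.

Step 27
Reactants: 42 tris-silyl ether
Product: 43 pentaol (C2/C9/C14/C16 and tertiary C8 hydroxyls free)
Conditions: HF·pyridine, pyridine, THF, 0 °C → rt
Reagents that add atoms: none
Why: buffered HF·pyridine removes the triethylsilyl and both tert-butyldimethylsilyl ethers without base, which protects the β-hydroxy lactone from elimination and C17 from epimerisation.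

Step 28
Reactants: 43 pentaol
Product: 44 CNP0277472.2 (C2/C9/C14/C16 tetraacetate; C8 OH free)
Conditions: Ac2O, pyridine, DMAP (cat.), CH2Cl2, 0 °C → rt
Reagents that add atoms: acetic anhydride, CC(=O)OC(C)=O
Why: acetylation esterifies the primary and the three secondary hydroxyls, while the hindered tertiary C8 hydroxyl should stay free.

**Compound list**

1 | pent-1-yn-3-ol (racemic) | C#CC(O)CC | starting material
2 | pent-1-yn-3-one | C#CC(=O)CC | intermediate
3 | 4-methoxybenzyl alcohol | COc1ccc(CO)cc1 | starting material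
4 | (E)-1-(4-methoxybenzyloxy)pent-1-en-3-one | CCC(=O)/C=C/OCc1ccc(OC)cc1 | intermediate
5 | (1E,3Z)-1-(4-methoxybenzyloxy)-3-(tert-butyldimethylsilyloxy)penta-1,3-diene | C/C=C(O[Si](C)(C)C(C)(C)C)/C=C/OCc1ccc(OC)cc1 | intermediate
6 | (tert-butyldimethylsilyloxy)acetaldehyde | O=CCO[Si](C)(C)C(C)(C)C | starting material
7 | 2-(triphenylphosphoranylidene)propanal | CC(C=O)=P(c1ccccc1)(c1ccccc1)c1ccccc1 | starting material
8 | (E)-4-(tert-butyldimethylsilyloxy)-2-methylbut-2-enal | O=C/C(C)=C/CO[Si](C)(C)C(C)(C)C | intermediate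
9 | cycloadduct, (1R,2S,5S,6S)-4-(tert-butyldimethylsilyloxy)-6-[(tert-butyldimethylsilyloxy)methyl]-2-(4-methoxybenzyloxy)-1,5-dimethylcyclohex-3-ene-1-carbaldehyde | CC(C)(C)[Si](C)(C)OC[C@H]1[C@H](C)C(O[Si](C)(C)C(C)(C)C)=C[C@H](OCc2ccc(OC)cc2)[C@]1(C)C=O | intermediate
10 | vinylmagnesium bromide | C=C[Mg]Br | starting material
11 | (2S)-allylic alcohol, C2 carbinol with C3=C4 vinyl group | CC(C)(C)[Si](C)(C)OC[C@H]1[C@H](C)C(O[Si](C)(C)C(C)(C)C)=C[C@H](OCc2ccc(OC)cc2)[C@]1(C)[C@@H](O)C=C | intermediate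
12 | C2 TBS ether of 11 | CC(C)(C)[Si](C)(C)OC[C@H]1[C@H](C)C(O[Si](C)(C)C(C)(C)C)=C[C@H](OCc2ccc(OC)cc2)[C@]1(C)[C@@H](O[Si](C)(C)C(C)(C)C)C=C | intermediate
13 | C12 ketone | CC(C)(C)[Si](C)(C)OC[C@H]1[C@H](C)C(=O)C[C@H](OCc2ccc(OC)cc2)[C@]1(C)[C@@H](O[Si](C)(C)C(C)(C)C)C=C | intermediate
14 | C11=C12 enol triflate | CC(C)(C)[Si](C)(C)OC[C@H]1C(C)=C(OS(=O)(=O)C(F)(F)F)C[C@H](OCc2ccc(OC)cc2)[C@]1(C)[C@@H](O[Si](C)(C)C(C)(C)C)C=C | intermediate
15 | cyclohexene with C11=C12 olefin, C9 OTBS | CC(C)(C)[Si](C)(C)OC[C@H]1C(C)=CC[C@H](OCc2ccc(OC)cc2)[C@]1(C)[C@@H](O[Si](C)(C)C(C)(C)C)C=C | intermediate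
16 | C9 primary alcohol | OC[C@H]1C(C)=CC[C@H](OCc2ccc(OC)cc2)[C@]1(C)[C@@H](O[Si](C)(C)C(C)(C)C)C=C | intermediate
17 | C9 aldehyde | O=C[C@H]1C(C)=CC[C@H](OCc2ccc(OC)cc2)[C@]1(C)[C@@H](O[Si](C)(C)C(C)(C)C)C=C | intermediate
18 | 3,4-dimethoxybenzyl alcohol | COc1ccc(CO)cc1OC | starting material
19 | bromoacetic acid | OC(=O)CBr | starting material
20 | 2-(3,4-dimethoxybenzyloxy)acetic acid | COc1ccc(COCC(O)=O)cc1OC | intermediate
21 | (R)-4-benzyl-2-oxazolidinone | O=C1N[C@H](Cc2ccccc2)CO1 | starting material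
22 | mixed pivalic anhydride of 20 (not isolated) | COc1ccc(COCC(=O)OC(=O)C(C)(C)C)cc1OC | intermediate
23 | (R)-4-benzyl-3-[2-(3,4-dimethoxybenzyloxy)acetyl]oxazolidin-2-one | COc1ccc(COCC(=O)N2[C@H](Cc3ccccc3)COC2=O)cc1OC | intermediate
24 | dibutylboron (Z)-enolate of 23 (not isolated) | COc1ccc(CO/C=C(\OB(CCCC)CCCC)N2[C@H](Cc3ccccc3)COC2=O)cc1OC | intermediate
25 | syn-aldol adduct (8R,9S), C7 acyl oxazolidinone, C8 ODMB, C9 OH | O=C1OC[C@@H](Cc2ccccc2)N1C(=O)[C@H](OCc3ccc(OC)c(OC)c3)[C@@H](O)[C@H]4C(C)=CC[C@H](OCc5ccc(OC)cc5)[C@]4(C)[C@@H](O[Si](C)(C)C(C)(C)C)C=C | intermediate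
26 | C7 Weinreb amide, C9 OH | CON(C)C(=O)[C@H](OCc1ccc(OC)c(OC)c1)[C@@H](O)[C@H]2C(C)=CC[C@H](OCc3ccc(OC)cc3)[C@]2(C)[C@@H](O[Si](C)(C)C(C)(C)C)C=C | intermediate
27 | C7 Weinreb amide, C9 OTES | CON(C)C(=O)[C@H](OCc1ccc(OC)c(OC)c1)[C@@H](O[Si](CC)(CC)CC)[C@H]2C(C)=CC[C@H](OCc3ccc(OC)cc3)[C@]2(C)[C@@H](O[Si](C)(C)C(C)(C)C)C=C | intermediate
28 | tert-butyldimethyl(prop-2-yn-1-yloxy)silane | C#CCO[Si](C)(C)C(C)(C)C | starting material
29 | lithium acetylide of 28 (not isolated) | [Li]C#CCO[Si](C)(C)C(C)(C)C | intermediate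
30 | ynone (C7 ketone, C5≡C6, C16 OTBS) | CC(C)(C)[Si](C)(C)OCC#CC(=O)[C@H](OCc1ccc(OC)c(OC)c1)[C@@H](O[Si](CC)(CC)CC)[C@H]2C(C)=CC[C@H](OCc3ccc(OC)cc3)[C@]2(C)[C@@H](O[Si](C)(C)C(C)(C)C)C=C | intermediate
31 | (7S)-propargylic alcohol | CC(C)(C)[Si](C)(C)OCC#C[C@H](O)[C@H](OCc1ccc(OC)c(OC)c1)[C@@H](O[Si](CC)(CC)CC)[C@H]2C(C)=CC[C@H](OCc3ccc(OC)cc3)[C@]2(C)[C@@H](O[Si](C)(C)C(C)(C)C)C=C | intermediate
32 | cyclic sodium alkenylalanate (Al on C5 and O7; not isolated) | CC(C)(C)[Si](C)(C)OCC1=C[C@@H]([C@H](OCc2ccc(OC)c(OC)c2)[C@@H](O[Si](CC)(CC)CC)[C@H]3C(C)=CC[C@H](OCc4ccc(OC)cc4)[C@]3(C)[C@@H](O[Si](C)(C)C(C)(C)C)C=C)O[Al-]1(OCCOC)OCCOC.[Na+] | intermediate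
33 | (Z)-vinyl iodide (I on C5, cis to C7), C7 OH | CC(C)(C)[Si](C)(C)OC/C(I)=C/[C@H](O)[C@H](OCc1ccc(OC)c(OC)c1)[C@@H](O[Si](CC)(CC)CC)[C@H]2C(C)=CC[C@H](OCc3ccc(OC)cc3)[C@]2(C)[C@@H](O[Si](C)(C)C(C)(C)C)C=C | intermediate
34 | C4 B-alkyl-9-BBN borane, C7 O-borinate (not isolated) | CC(C)(C)[Si](C)(C)OC/C(I)=C/[C@H](OB1C2CCCC1CCC2)[C@H](OCc3ccc(OC)c(OC)c3)[C@@H](O[Si](CC)(CC)CC)[C@H]4C(C)=CC[C@H](OCc5ccc(OC)cc5)[C@]4(C)[C@@H](O[Si](C)(C)C(C)(C)C)CCB6C7CCCC6CCC7 | intermediate
35 | ten-membered carbocycle, C7 OH, C8 ODMB, C9 OTES, C2 OTBS, C14 OPMB, C16 OTBS | CC(C)(C)[Si](C)(C)OC/C1=C/[C@H](O)[C@H](OCc2ccc(OC)c(OC)c2)[C@@H](O[Si](CC)(CC)CC)[C@H]3C(C)=CC[C@H](OCc4ccc(OC)cc4)[C@]3(C)[C@@H](O[Si](C)(C)C(C)(C)C)CC1 | intermediate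
36 | 2-bromopropanoyl bromide (racemic) | CC(Br)C(Br)=O | starting material
37 | C7 2-bromopropanoate | CC(C)(C)[Si](C)(C)OC/C1=C/[C@H](OC(=O)C(C)Br)[C@H](OCc2ccc(OC)c(OC)c2)[C@@H](O[Si](CC)(CC)CC)[C@H]3C(C)=CC[C@H](OCc4ccc(OC)cc4)[C@]3(C)[C@@H](O[Si](C)(C)C(C)(C)C)CC1 | intermediate
38 | C8 alcohol | CC(C)(C)[Si](C)(C)OC/C1=C/[C@H](OC(=O)C(C)Br)[C@H](O)[C@@H](O[Si](CC)(CC)CC)[C@H]3C(C)=CC[C@H](OCc4ccc(OC)cc4)[C@]3(C)[C@@H](O[Si](C)(C)C(C)(C)C)CC1 | intermediate
39 | C8 ketone | CC(C)(C)[Si](C)(C)OC/C1=C/[C@H](OC(=O)C(C)Br)C(=O)[C@@H](O[Si](CC)(CC)CC)[C@H]3C(C)=CC[C@H](OCc4ccc(OC)cc4)[C@]3(C)[C@@H](O[Si](C)(C)C(C)(C)C)CC1 | intermediate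
40 | samarium(III) ester enolate of 39 (not isolated) | CC(C)(C)[Si](C)(C)OC/C1=C/[C@H](OC(O[Sm](I)I)=CC)C(=O)[C@@H](O[Si](CC)(CC)CC)[C@H]3C(C)=CC[C@H](OCc4ccc(OC)cc4)[C@]3(C)[C@@H](O[Si](C)(C)C(C)(C)C)CC1 | intermediate
41 | trans-fused γ-lactone (8S,17R), C8 OH | CC(C)(C)[Si](C)(C)OC/C1=C/[C@@H]2OC(=O)[C@H](C)[C@@]2(O)[C@@H](O[Si](CC)(CC)CC)[C@H]3C(C)=CC[C@H](OCc4ccc(OC)cc4)[C@]3(C)[C@@H](O[Si](C)(C)C(C)(C)C)CC1 | intermediate
42 | C14 alcohol | CC(C)(C)[Si](C)(C)OC/C1=C/[C@@H]2OC(=O)[C@H](C)[C@@]2(O)[C@@H](O[Si](CC)(CC)CC)[C@H]3C(C)=CC[C@H](O)[C@]3(C)[C@@H](O[Si](C)(C)C(C)(C)C)CC1 | intermediate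
43 | pentaol | OC/C1=C/[C@@H]2OC(=O)[C@H](C)[C@@]2(O)[C@@H](O)[C@H]3C(C)=CC[C@H](O)[C@]3(C)[C@@H](O)CC1 | intermediate
44 | CNP0277472.2 | CC(=O)OC/C1=C/[C@@H]2OC(=O)[C@H](C)[C@@]2(O)[C@@H](OC(C)=O)[C@H]2C(C)=CC[C@H](OC(C)=O)[C@]2(C)[C@@H](OC(C)=O)CC1 | target

**Totals and risks**

Total step count: 28 (step 4 makes the dienophile, steps 13 and 14 the aldol reagent). Longest linear sequence: 25 steps (1–3, 5–12, 15–28).

Steps most likely to fail:

Step 21. Intermolecular coupling (oligomerisation), protodeboronation and β-hydride elimination of the alkylpalladium species may outrun closure of the strained ten-membered ring. The fallback sets out from vinyl iodide 33 and closes the ring by metathesis at C3=C4 instead. Stille coupling of 33 with tributyl(vinyl)stannane (Pd2(dba)3, AsPh3, CuI, NMP) would give the 1,3-diene F1. Ring-closing metathesis of its two terminal vinyl groups (second-generation Grubbs catalyst, CH2Cl2, reflux, high dilution) would give the macrocyclic triene F2. Diimide (2-nitrobenzenesulfonylhydrazide, Et3N) would then reduce only the disubstituted C3=C4 bond, and the route is rejoined at carbocycle 35.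

Step 25. Electron transfer to the doubly α-oxygenated ketone (ketyl formation with loss of the C7 or C9 oxygen) may compete with enolate formation, and the enolate may attack the wrong face of the C8 carbonyl. The fallback sets out from macrocyclic alcohol 35 and builds the lactone as a butenolide first. Esterification with 2-(diethoxyphosphoryl)propanoic acid (DCC, DMAP) would give the phosphonate ester F3, selective DDQ cleavage of the dimethoxybenzyl ether the C8 alcohol F4, and Dess–Martin oxidation the keto phosphonate F5. Intramolecular Horner–Wadsworth–Emmons reaction (LiCl, DBU, MeCN) would give the C8=C17 butenolide F6. Nucleophilic (Weitz–Scheffer) epoxidation with tert-butyl hydroperoxide and DBU, expected on the exposed face of the macrocycle, would give the 8,17-epoxy lactone F7. Reductive opening of the α,β-epoxy lactone at C17 (SmI2, THF, N,N-dimethylethanolamine, −78 °C), with protonation placing the methyl group away from C9, rejoins the route at lactone 41.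

Step 9. Enolisation toward C13 would give the regioisomeric triflate and open the way to β-elimination of the C14 ether, and triflic anhydride may attack the PMB ether. The fallback sets out from ketone 13 and separates regiocontrol from triflation. Equilibrating silylation (Me3SiI, hexamethyldisilazane, CH2Cl2, −20 °C → rt) would give the more substituted trimethylsilyl enol ether F8. Methyllithium (THF, 0 °C) would release the regiodefined lithium enolate F9, which cannot eliminate the C14 ether. N-Phenyltriflimide at −78 °C would trap it, and the route is rejoined at enol triflate 14.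

**Further compounds**

F1 | step 21 | 1,3-diene (vinyl group on C5 in place of iodine; C7 OH free) | CC(C)(C)[Si](C)(C)OC/C(C=C)=C/[C@H](O)[C@H](OCc1ccc(OC)c(OC)c1)[C@@H](O[Si](CC)(CC)CC)[C@H]2C(C)=CC[C@H](OCc3ccc(OC)cc3)[C@]2(C)[C@@H](O[Si](C)(C)C(C)(C)C)C=C
F2 | step 21 | macrocyclic triene (ten-membered ring with cis C3=C4 conjugated to C5=C6) | [C@H]1(O[Si](C)(C)C(C)(C)C)/C=C\C(CO[Si](C)(C)C(C)(C)C)=C/[C@H](O)[C@H](OCc3ccc(OC)c(OC)c3)[C@@H](O[Si](CC)(CC)CC)[C@H]2C(C)=CC[C@H](OCc4ccc(OC)cc4)[C@]12C
F3 | step 25 | C7 2-(diethoxyphosphoryl)propanoate of 35 | CC(C)(C)[Si](C)(C)OC/C1=C/[C@H](OC(=O)C(C)P(=O)(OCC)OCC)[C@H](OCc2ccc(OC)c(OC)c2)[C@@H](O[Si](CC)(CC)CC)[C@H]3C(C)=CC[C@H](OCc4ccc(OC)cc4)[C@]3(C)[C@@H](O[Si](C)(C)C(C)(C)C)CC1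
F4 | step 25 | C8 alcohol of the phosphonate ester | CC(C)(C)[Si](C)(C)OC/C1=C/[C@H](OC(=O)C(C)P(=O)(OCC)OCC)[C@H](O)[C@@H](O[Si](CC)(CC)CC)[C@H]3C(C)=CC[C@H](OCc4ccc(OC)cc4)[C@]3(C)[C@@H](O[Si](C)(C)C(C)(C)C)CC1
F5 | step 25 | C8 keto phosphonate | CC(C)(C)[Si](C)(C)OC/C1=C/[C@H](OC(=O)C(C)P(=O)(OCC)OCC)C(=O)[C@@H](O[Si](CC)(CC)CC)[C@H]3C(C)=CC[C@H](OCc4ccc(OC)cc4)[C@]3(C)[C@@H](O[Si](C)(C)C(C)(C)C)CC1
F6 | step 25 | C8=C17 butenolide | CC(C)(C)[Si](C)(C)OC/C1=C/[C@@H]2OC(=O)C(C)=C2[C@@H](O[Si](CC)(CC)CC)[C@H]3C(C)=CC[C@H](OCc4ccc(OC)cc4)[C@]3(C)[C@@H](O[Si](C)(C)C(C)(C)C)CC1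
F7 | step 25 | 8,17-epoxy lactone (epoxide oxygen on the face of the later C8 hydroxyl) | CC(C)(C)[Si](C)(C)OC/C1=C/[C@@H]2OC(=O)[C@]3(C)O[C@]23[C@@H](O[Si](CC)(CC)CC)[C@H]4C(C)=CC[C@H](OCc5ccc(OC)cc5)[C@]4(C)[C@@H](O[Si](C)(C)C(C)(C)C)CC1
F8 | step 9 | C11=C12 trimethylsilyl enol ether | CC(C)(C)[Si](C)(C)OC[C@H]1C(C)=C(O[Si](C)(C)C)C[C@H](OCc2ccc(OC)cc2)[C@]1(C)[C@@H](O[Si](C)(C)C(C)(C)C)C=C
F9 | step 9 | C11=C12 lithium enolate | CC(C)(C)[Si](C)(C)OC[C@H]1C(C)=C(O[Li])C[C@H](OCc2ccc(OC)cc2)[C@]1(C)[C@@H](O[Si](C)(C)C(C)(C)C)C=C
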